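**The question.** How much Z, the adduct of E with two D, stands after 8.0 d in each of three flasks that differ in their charge of D?

| flask | E | D | remark | time |
|---|---|---|---|---|
| birch | 0.050 M | 0.021 M | run made earlier |  |
| ash | 0.050 M | 0.16 M | run made earlier |  |
| north-west | 0.050 M | 0.0250 M |  | 8.0 d |
| north-east | 0.050 M | 0.125 M |  | 8.0 d |
| north | 0.050 M | 0.200 M |  | 8.0 d |

- birch (time / d: Z / %): 0.333: 0; 0.500: 1; 0.833: 0; 1.04: 2; 1.67: 2; 2.50: 3; 4.00: 0
- ash (time / d: Z / %): 0.208: 2; 0.625: 9; 1.04: 12; 1.67: 9; 2.50: 14; 3.00: 16; 4.00: 12

(each reading ± 1.5 percentage points)

- amount of Z at the end, in percent of the E charged, for each flask in turn (north-west, north-east, north)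

**Main step.** Begin with one step, E plus two D giving Z, and ask for its end state. Then north-west, with D as limiting reagent, has a ceiling of 25.0 %, and north has 100 %. But ash reads 9 % at 0.625 d, then levels near 12.6 %, the mean of its last five readings, far below its ceiling.

**Adding a loss.** Now suppose D also adds to Z, so that Z is a stock fed at one end and drained at the other. Such a stock levels at its feed rate times its time constant. In ash, the level over the early rate of rise reads 0.875 d. Call this average stay of a Z the Z lifetime, and let it scale as one over D (pseudo-first-order). Birch reads near 1.75 % on average over its last four readings. So the ratio of the ash level to the birch level reads 7.20, with the scatter of such small readings, and this is close to the ratio of their D charges, 7.62, so I take the level as proportional to D, which makes the feed go as D squared. That gives levels of 1.97 %, 9.84 % and 15.8 %.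

**Adding the drain.** The level also rests on the E left. Scaling the early rise of ash, the charge of E drains with a time of 284 d in north-west, 11.4 d in north-east and 4.44 d in north. Multiplying each level by its decay over the run, and leaving out the fall of D, I reckon 1.91 %, 4.87 % and 2.60 %. In this reckoning north ends lower than north-east because its drain time is shorter than the run, while that of north-east is longer.

**The result.** The forecast stands at 1 %, 10 % and 20 %, and of the last it admits “real uncertainty”. The flasks give 3.08 %, 10.4 % and 6.72 %: north is lower than north-east, as I reckoned, though north-east stands at 2.14 times my figure.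

    E + D → J (k = 0.130 M⁻¹ h⁻¹)
    D + J → Z (k = 0.420 M⁻¹ h⁻¹)
    D + Z → Q (k = 0.250 M⁻¹ h⁻¹)
    D + Q → L (k = 0.210 M⁻¹ h⁻¹)
    Z ⇌ X (K = 0.560, k = 0.0240 h⁻¹)
    J → G (k = 0.0190 h⁻¹)

**Lifetime again.** In north at 8.00 d, D stands at 33.7 % of its charge, so the Z lifetime is 2.08 d, a quarter of the run, and E left, 6.52 %, is close to Z, 6.72 %. In north-east, with D at 28.1 % of its charge, the lifetime is 3.99 d, half of the run, and E left is 19.2 % against Z at 10.4 %.

The data stem from a simulated flask with constants of no real substance, noise included.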